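## Retrosynthetic overview

1. The whole flavanone skeleton (rings A, C and B) and its only stereocentre, C2 (S), are bought intact in natural (2S)-liquiritigenin (1). No ring is constructed, and C2 is never made or broken.
2. The prenyl source is 2-methylbut-3-en-2-ol (2), activated with Boc2O (3) as the tert-prenyl carbonate 4.
3. Key disconnection: 1 + 4 give the bis(1,1-dimethylallyl) ether 5 by Pd-catalysed O-tert-prenylation. One double aromatic Claisen [3,3] rearrangement of 5 then forms both aryl–prenyl C–C bonds (C8 and C3') of glabrol (6).

Assumption: commercial natural (2S)-liquiritigenin (licorice aglycone) is taken as essentially enantiopure; its ee should be confirmed by chiral HPLC on receipt.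

## Route

**Step 1**
Reactants: 2, 2-methylbut-3-en-2-ol; 3, di-tert-butyl dicarbonate
Product: 4, tert-butyl (2-methylbut-3-en-2-yl) carbonate
Conditions: n-BuLi (1.05 equiv), THF, −78 → 0 °C; then Boc2O (1.1 equiv), 0 °C → rt, 3 h; short silica plug
Reagents that add atoms: Boc2O (compound 3), CC(C)(C)OC(=O)OC(=O)OC(C)(C)C (supplies the t-BuO–C(=O) unit)
Why: The lithium alkoxide of the tertiary allylic alcohol is acylated by Boc2O (nucleophilic acyl substitution with loss of t-BuOCO2⁻), giving the carbonate without allylic transposition; no stereocentre is involved.

**Step 2**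
Reactants: 1, (2S)-liquiritigenin [(2S)-7-hydroxy-2-(4-hydroxyphenyl)chroman-4-one]; 4, tert-butyl (2-methylbut-3-en-2-yl) carbonate (3 equiv)
Product: 5, (2S)-7-[(2-methylbut-3-en-2-yl)oxy]-2-{4-[(2-methylbut-3-en-2-yl)oxy]phenyl}chroman-4-one
Conditions: Pd(PPh3)4 (5 mol %), degassed THF, 0 °C, 1–3 h, stopped as soon as the mono-ethers are consumed; filter through neutral alumina, concentrate below 30 °C, use promptly
Reagents that add atoms: carbonate 4, C=CC(C)(C)OC(=O)OC(C)(C)C (each equivalent transfers one C5H9 1,1-dimethylallyl group; CO2 and t-BuOH are lost)
Why: In this decarboxylative Tsuji–Trost O-allylation the phenoxide attacks the more substituted terminus of the π-(1,1-dimethylallyl)Pd cation under kinetic control to give the tertiary aryl ether, and because no external base is added the flavanone is not opened by retro-oxa-Michael reaction, so C2 stays (S).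

**Step 3**
Reactants: 5, the bis(1,1-dimethylallyl) ether
Product: 6, glabrol [(2S)-7-hydroxy-2-[4-hydroxy-3-(3-methylbut-2-en-1-yl)phenyl]-8-(3-methylbut-2-en-1-yl)chroman-4-one]
Conditions: degassed o-xylene (0.05 M), BHT (cat.), base-washed sealed tube, 130 °C, 4–6 h; SiO2 chromatography to remove the minor 6-prenyl regioisomer; chiral HPLC check of ee
Reagents that add atoms: none
Why: Each tertiary allyl aryl ether undergoes a concerted aromatic Claisen [3,3] shift with allyl inversion (1,1-dimethylallyl on O becomes prenyl on the ortho carbon), followed by rearomatising tautomerisation; ring A is expected to react mainly at C8 because the vinylogous-ester conjugation gives C7–C8 the higher double-bond character, ring B has two equivalent ortho positions, and the neutral thermal medium leaves the remote C2 (S) centre untouched.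

## Compound list

1 | (2S)-liquiritigenin, (2S)-7-hydroxy-2-(4-hydroxyphenyl)chroman-4-one | Oc1ccc([C@@H]2CC(=O)c3ccc(O)cc3O2)cc1 | starting material (chiral pool)
2 | 2-methylbut-3-en-2-ol | CC(C)(O)C=C | starting material
3 | di-tert-butyl dicarbonate (Boc2O) | CC(C)(C)OC(=O)OC(=O)OC(C)(C)C | starting material
4 | tert-butyl (2-methylbut-3-en-2-yl) carbonate | C=CC(C)(C)OC(=O)OC(C)(C)C | intermediate (reagent)
5 | (2S)-7-[(2-methylbut-3-en-2-yl)oxy]-2-{4-[(2-methylbut-3-en-2-yl)oxy]phenyl}chroman-4-one | C=CC(C)(C)Oc1ccc([C@@H]2CC(=O)c3ccc(OC(C)(C)C=C)cc3O2)cc1 | intermediate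
6 | glabrol, (2S)-7-hydroxy-2-[4-hydroxy-3-(3-methylbut-2-en-1-yl)phenyl]-8-(3-methylbut-2-en-1-yl)chroman-4-one | CC(C)=CCc1cc([C@@H]2CC(=O)c3ccc(O)c(CC=C(C)C)c3O2)ccc1O | target

## Summary

Total steps: 3. Longest linear sequence: 3 (2 → 4 → 5 → 6), of which 2 steps are from the chiral starting material 1.

Steps most likely to fail, in order:

1. **Step 3 (double Claisen).** Risks are partial ring-A rearrangement to C6, loss of isoprene from the tertiary ethers, and thermal erosion of ee through flavanone–chalcone equilibration of the free 4'-phenol. Fallback: give up the thermal rearrangement and install the prenyl groups by cross-coupling at 60 °C or below. This means ortho-iodination of 1 (NIS) to the 8,3'-diiodide, purified as the single regioisomer, then double Stille coupling with tributyl(3-methylbut-2-enyl)stannane (Pd2dba3/AsPh3). Ring-A iodination carries its own C8/C6 question, so this mainly cures the thermal problems.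

2. **Step 2 (Pd O-tert-prenylation).** Risks are Pd-mediated equilibration to the linear prenyl ethers (which would give reverse-prenyl groups after Claisen), incomplete bis-etherification, and phenoxide-induced ring opening. Fallback: a propargyl detour that cannot isomerise. Cu-catalysed O-alkylation with 2-methylbut-3-yn-2-yl trifluoroacetate (from 2-methylbut-3-yn-2-ol and TFAA; CuCl2 cat., DBU, MeCN, −5 °C) gives the bis(1,1-dimethylpropargyl) ether, and Lindlar semi-hydrogenation then gives 5 (one extra step).

3. **Step 1 (carbonate 4).** Risks are elimination or decomposition of the acid- and heat-sensitive tertiary allylic carbonate on purification. Fallback: skip the carbonate and make 5 directly by Pd(0)/carboxylic-acid-catalysed hydroalkoxylation of commercial 3-methylbuta-1,2-diene with the phenols of 1. This generates the same π-(1,1-dimethylallyl)Pd intermediate from the allene and removes one step, but I am less sure of the precedent for phenols with this allene.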